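Ring A is disconnected back to the two carboxyl carbons of a cyclohexene-1,1-dicarboxylic acid, which a catalytic enantioselective bromolactonisation tells apart. The step exploits the 1,4-relationship across ring B between spiro C7 and tertiary C10 and the trans C10–heteroatom/C11–Br pair: in one operation it bridges C7 to C10 by a temporary δ-lactone, adds bromine to C11 on the face of the future C6, and fixes C7, C10 and C11 together. The precursor is the prochiral 4-methylcyclohex-3-ene-1,1-dicarboxylic acid, whose carboxyls are enantiotopic; the lactonised one becomes C2, the free one C6.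

Key step: step 4

Remark on numbering: atoms are numbered along the target SMILES (C1 exocyclic CH2, C2, C3 carbinol, C4, C5 bromoalkene carbon, C6 CMe2, C7 spiro, C8, C9, C10 C(Me)Cl, C11 CHBr, C12; ring A = C2–C7, ring B = C7–C12). The lactone acid 6 maps onto the target with its lactone carbonyl as C2, its free acid as C6 and C10–O replaced by C10–Cl with retention; the structures are mutually consistent and needed no correction.

Assumption: (DHQD)2PHAL is taken to deliver 6 as drawn; if the antipode forms, the pseudo-enantiomeric (DHQ)2PHAL is used, and the sense is to be secured by crystallography of 6.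

Step 1
Reactants: 1 diethyl 2-(prop-2-en-1-yl)propanedioate (diethyl allylmalonate); 2 4-bromo-2-methylbut-1-ene
Product: 3 diethyl 2-(3-methylbut-3-en-1-yl)-2-(prop-2-en-1-yl)propanedioate
Conditions: NaH, DMF, 0 °C; then 2, 60 °C
Reagents that add atoms: none
Why: Malonic ester alkylation (SN2 of the sodium enolate on the primary homoallylic bromide) should install the second alkene arm; no stereocentre is formed.

Step 2
Reactants: 3 diethyl 2-(3-methylbut-3-en-1-yl)-2-(prop-2-en-1-yl)propanedioate
Product: 4 diethyl 4-methylcyclohex-3-ene-1,1-dicarboxylate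
Conditions: [RuCl2(=CHPh)(H2IMes)(PCy3)] (2 mol %), CH2Cl2, 40 °C
Reagents that add atoms: none
Why: Ring-closing metathesis of a terminal and a 1,1-disubstituted alkene, helped by the geminal diester, should close the trisubstituted cyclohexene with the methyl group unambiguously at C10.

Step 3
Reactants: 4 diethyl 4-methylcyclohex-3-ene-1,1-dicarboxylate
Product: 5 4-methylcyclohex-3-ene-1,1-dicarboxylic acid
Conditions: KOH, EtOH/H2O, reflux; then aq. HCl, 0 °C
Reagents that add atoms: potassium hydroxide, [K+].[OH-]
Why: Saponification of both esters and cold acidification should give the geminal diacid below its decarboxylation temperature; its two carboxyls are enantiotopic.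

Step 4
Reactants: 5 4-methylcyclohex-3-ene-1,1-dicarboxylic acid
Product: 6 (1S,4R,6S)-6-bromo-1-methyl-3-oxo-2-oxabicyclo[2.2.2]octane-4-carboxylic acid
Conditions: NBS (1.1 equiv), (DHQD)2PHAL (10 mol %), CHCl3/toluene, −40 °C
Reagents that add atoms: N-bromosuccinimide, O=C1CCC(=O)N1Br
Why: The quinuclidine base of the catalyst holds one carboxyl as an ion pair while the catalyst-bound bromenium from NBS is delivered to one enantiotopic face of the C10=C11 bond, and the carboxylate on the opposite face attacks tertiary C10 anti to the bromonium; the closest known reaction type is catalytic asymmetric halolactonisation of alkenoic acids in its desymmetrising mode. The ring closes as a δ-lactone through a boat of ring B (6-exo-trig counted through C8–C9, Markovnikov at C10), giving the 2-oxabicyclo[2.2.2]octanone. C10 and C11 are set by the anti addition and their absolute sense by the catalyst's choice of alkene face; C7 becomes stereogenic at the same moment because only the carboxyl cis to the new C10–O bond can bridge, so its configuration is tied geometrically to C10. The step needs enantiotopic-face (equivalently carboxyl) discrimination, which only the chiral catalyst supplies, and δ- over γ-regioselectivity, which the methyl group secures by placing the positive charge of the bromonium on tertiary C10; low temperature and a weakly polar medium hold back the uncatalysed reaction. Bromine thereby ends on the face of the free carboxyl, the future C6.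

Step 5
Reactants: 6 (1S,4R,6S)-6-bromo-1-methyl-3-oxo-2-oxabicyclo[2.2.2]octane-4-carboxylic acid
Product: 8 (1S,4R,6S)-4-acetyl-6-bromo-1-methyl-2-oxabicyclo[2.2.2]octan-3-one, via acid chloride 7 (not isolated)
Conditions: (COCl)2, cat. DMF, CH2Cl2, 0 °C to rt; then Me2CuLi (from MeLi, CuI), Et2O/THF, −78 °C
Reagents that add atoms: lithium dimethylcuprate, [Li+].C[Cu-]C (made in the flask from methyllithium, [Li]C, and CuI)
Why: Acid chloride formation followed by acylation of the cuprate (ketone synthesis from an acyl chloride) should stop at the methyl ketone, while the cage lactone keeps the bromohydrin masked and the bridge bromide, hindered and without an antiperiplanar β-hydrogen, is left alone.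

Step 6
Reactants: 8 (1S,4R,6S)-4-acetyl-6-bromo-1-methyl-2-oxabicyclo[2.2.2]octan-3-one
Product: 9 (1S,4R,6S)-6-bromo-1-methyl-4-(prop-1-en-2-yl)-2-oxabicyclo[2.2.2]octan-3-one
Conditions: Ph3PCH3Br, KHMDS, THF, 0 to 50 °C
Reagents that add atoms: methyltriphenylphosphonium bromide, C[P+](c1ccccc1)(c1ccccc1)c1ccccc1.[Br-]
Why: Wittig methylenation with a salt-free, non-nucleophilic-base-derived ylide should turn the acetyl group into the isopropenyl group (future C6 with one methyl and the CH2 that becomes the second), the ketone being far more reactive than the hindered lactone.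

Step 7
Reactants: 9 (1S,4R,6S)-6-bromo-1-methyl-4-(prop-1-en-2-yl)-2-oxabicyclo[2.2.2]octan-3-one
Product: 11 (1R,3S,4S)-3-bromo-4-chloro-4-methyl-1-(prop-1-en-2-yl)cyclohexane-1-carbaldehyde, via chloro acid chloride 10 (not isolated)
Conditions: SOCl2, ZnCl2 (10 mol %), CH2Cl2, rt to 40 °C; evaporate; then LiAlH(OtBu)3, THF, −78 °C
Reagents that add atoms: thionyl chloride, O=S(Cl)Cl
Why: Lewis-acid-assisted alkyl–oxygen cleavage of the tertiary lactone by thionyl chloride (the lactone to ω-chloroacyl chloride reaction) should run through the C10/C11 bromonium ion, the antiperiplanar C11–Br displacing the carboxylate and chloride reopening at tertiary C10 on the face the oxygen left (neighbouring-group participation, double inversion, net retention), after which the acyl chloride, unable to re-lactonise, is reduced selectively to the aldehyde.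

Step 8
Reactants: 11 (1R,3S,4S)-3-bromo-4-chloro-4-methyl-1-(prop-1-en-2-yl)cyclohexane-1-carbaldehyde
Product: 13 2-[(1R,3S,4S)-3-bromo-4-chloro-4-methyl-1-(prop-1-en-2-yl)cyclohexyl]acetaldehyde, via enol ether 12 (not isolated)
Conditions: MeOCH2PPh3Cl, KHMDS, THF, −78 to 0 °C; then 2 M HCl, THF, rt
Reagents that add atoms: (methoxymethyl)triphenylphosphonium chloride, COC[P+](c1ccccc1)(c1ccccc1)c1ccccc1.[Cl-]; water, O
Why: Wittig reaction with the methoxymethylidene ylide and mild hydrolysis of the enol ether should homologate the non-enolisable aldehyde by one carbon (C3); the diequatorial bromochloride offers no antiperiplanar C–H/C–X pair to the base.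

Step 9
Reactants: 13 2-[(1R,3S,4S)-3-bromo-4-chloro-4-methyl-1-(prop-1-en-2-yl)cyclohexyl]acetaldehyde
Product: 14 2-[(1R,3S,4S)-3-bromo-4-chloro-4-methyl-1-(prop-1-en-2-yl)cyclohexyl]prop-2-enal
Conditions: aq. CH2O, pyrrolidine (10 mol %), propionic acid (10 mol %), iPrOH, 45 °C
Reagents that add atoms: formaldehyde, C=O
Why: Amine-catalysed Mannich condensation with formaldehyde and elimination (α-methylenation of an aldehyde) should place the exocyclic C1 methylene on C2 without strong base.

Step 10
Reactants: 14 2-[(1R,3S,4S)-3-bromo-4-chloro-4-methyl-1-(prop-1-en-2-yl)cyclohexyl]prop-2-enal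
Product: 15 2-[(1R,3S,4S)-3-bromo-4-chloro-4-methyl-1-(prop-1-en-2-yl)cyclohexyl]-5-(trimethylsilyl)pent-1-en-4-yn-3-ol (both carbinol epimers)
Conditions: TMSC≡CH, n-BuLi, THF, −78 °C; then 14; aq. NH4Cl
Reagents that add atoms: ethynyltrimethylsilane, C#C[Si](C)(C)C
Why: 1,2-Addition of the lithium acetylide to the enal should bring in C4 and C5; the carbinol configuration is irrelevant because C3 is oxidised in the next step.

Step 11
Reactants: 15 2-[(1R,3S,4S)-3-bromo-4-chloro-4-methyl-1-(prop-1-en-2-yl)cyclohexyl]-5-(trimethylsilyl)pent-1-en-4-yn-3-ol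
Product: 16 2-[(1R,3S,4S)-3-bromo-4-chloro-4-methyl-1-(prop-1-en-2-yl)cyclohexyl]-5-(trimethylsilyl)pent-1-en-4-yn-3-one
Conditions: Dess–Martin periodinane, CH2Cl2, 0 °C to rt
Reagents that add atoms: none
Why: Dess–Martin oxidation of the allylic/propargylic alcohol should give the cross-conjugated enynone under neutral conditions; oxidising before bromination removes the hydroxyl that could otherwise bromoetherify onto the isopropenyl group.

Step 12
Reactants: 16 2-[(1R,3S,4S)-3-bromo-4-chloro-4-methyl-1-(prop-1-en-2-yl)cyclohexyl]-5-(trimethylsilyl)pent-1-en-4-yn-3-one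
Product: 17 5-bromo-2-[(1R,3S,4S)-3-bromo-4-chloro-4-methyl-1-(prop-1-en-2-yl)cyclohexyl]pent-1-en-4-yn-3-one
Conditions: NBS, AgNO3 (10 mol %), acetone, rt, dark
Reagents that add atoms: N-bromosuccinimide, O=C1CCC(=O)N1Br
Why: Silver-catalysed bromodesilylation of the alkynylsilane (through a silver acetylide) should give the 1-bromoalkyne faster than NBS attacks either 1,1-disubstituted alkene.

Step 13
Reactants: 17 5-bromo-2-[(1R,3S,4S)-3-bromo-4-chloro-4-methyl-1-(prop-1-en-2-yl)cyclohexyl]pent-1-en-4-yn-3-one
Product: 18 (6S,8S,9S)-4,8-dibromo-9-chloro-5,5,9-trimethyl-1-methylidenespiro[5.5]undec-3-en-2-one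
Conditions: Fe(acac)3 (30 mol %), PhSiH3, EtOH/THF, 0 °C to rt, 0.01 M
Reagents that add atoms: none
Why: Proposed new method: iron-hydride hydrogen-atom transfer to the CH2 of the electron-richer isopropenyl group should give the tertiary C6 radical, which adds 6-endo-dig to C5, the bromine-bearing β-carbon of the ynone (polarity-matched and helped by the quaternary C7), and the α-keto vinyl radical at C4, which cannot expel bromine because a cyclohexyne would result, is reduced to C4–H; the closest known reaction types are the hydrogen-atom-transfer-initiated reductive Giese cyclisation of alkenes onto enones and radical conjugate addition to alkynones, neither shown on a 1-bromoalkynyl ketone.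

Step 14
Reactants: 18 (6S,8S,9S)-4,8-dibromo-9-chloro-5,5,9-trimethyl-1-methylidenespiro[5.5]undec-3-en-2-one
Product: 19 (2R,6S,8S,9S)-4,8-dibromo-9-chloro-5,5,9-trimethyl-1-methylidenespiro[5.5]undec-3-en-2-ol
Conditions: (S)-Me-CBS (20 mol %), catecholborane, toluene, −78 °C; then H2O
Reagents that add atoms: none
Why: Corey–Bakshi–Shibata reduction should deliver hydride 1,2 to the catalyst-bound dienone with the α-branched C2 alkenyl arm as the large group, setting C3 as R by reagent control (hydroxyl on the ring-A face that carries C8).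

Compound list
1 | diethyl 2-(prop-2-en-1-yl)propanedioate | CCOC(=O)C(CC=C)C(=O)OCC | starting material
2 | 4-bromo-2-methylbut-1-ene | C=C(C)CCBr | starting material
3 | diethyl 2-(3-methylbut-3-en-1-yl)-2-(prop-2-en-1-yl)propanedioate | CCOC(=O)C(CC=C)(CCC(C)=C)C(=O)OCC | intermediate
4 | diethyl 4-methylcyclohex-3-ene-1,1-dicarboxylate | CCOC(=O)C1(CCC(C)=CC1)C(=O)OCC | intermediate
5 | 4-methylcyclohex-3-ene-1,1-dicarboxylic acid | CC1=CCC(CC1)(C(=O)O)C(=O)O | intermediate
6 | (1S,4R,6S)-6-bromo-1-methyl-3-oxo-2-oxabicyclo[2.2.2]octane-4-carboxylic acid | OC(=O)[C@]12CC[C@](C)(OC1=O)[C@@H](Br)C2 | intermediate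
7 | (1S,4S,6S)-6-bromo-1-methyl-3-oxo-2-oxabicyclo[2.2.2]octane-4-carbonyl chloride (not isolated) | ClC(=O)[C@]12CC[C@](C)(OC1=O)[C@@H](Br)C2 | intermediate
8 | (1S,4R,6S)-4-acetyl-6-bromo-1-methyl-2-oxabicyclo[2.2.2]octan-3-one | CC(=O)[C@]12CC[C@](C)(OC1=O)[C@@H](Br)C2 | intermediate
9 | (1S,4R,6S)-6-bromo-1-methyl-4-(prop-1-en-2-yl)-2-oxabicyclo[2.2.2]octan-3-one | C=C(C)[C@]12CC[C@](C)(OC1=O)[C@@H](Br)C2 | intermediate
10 | (1R,3S,4S)-3-bromo-4-chloro-4-methyl-1-(prop-1-en-2-yl)cyclohexane-1-carbonyl chloride (not isolated) | C=C(C)[C@@]1(C(=O)Cl)CC[C@](C)(Cl)[C@@H](Br)C1 | intermediate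
11 | (1R,3S,4S)-3-bromo-4-chloro-4-methyl-1-(prop-1-en-2-yl)cyclohexane-1-carbaldehyde | C=C(C)[C@@]1(C=O)CC[C@](C)(Cl)[C@@H](Br)C1 | intermediate
12 | (1S,3S,4S)-3-bromo-4-chloro-1-(2-methoxyethenyl)-4-methyl-1-(prop-1-en-2-yl)cyclohexane (alkene geometry unassigned; not isolated) | C=C(C)[C@@]1(C=COC)CC[C@](C)(Cl)[C@@H](Br)C1 | intermediate
13 | 2-[(1R,3S,4S)-3-bromo-4-chloro-4-methyl-1-(prop-1-en-2-yl)cyclohexyl]acetaldehyde | C=C(C)[C@@]1(CC=O)CC[C@](C)(Cl)[C@@H](Br)C1 | intermediate
14 | 2-[(1R,3S,4S)-3-bromo-4-chloro-4-methyl-1-(prop-1-en-2-yl)cyclohexyl]prop-2-enal | C=C(C)[C@@]1(C(=C)C=O)CC[C@](C)(Cl)[C@@H](Br)C1 | intermediate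
15 | 2-[(1R,3S,4S)-3-bromo-4-chloro-4-methyl-1-(prop-1-en-2-yl)cyclohexyl]-5-(trimethylsilyl)pent-1-en-4-yn-3-ol (both carbinol epimers) | C=C(C)[C@@]1(C(=C)C(O)C#C[Si](C)(C)C)CC[C@](C)(Cl)[C@@H](Br)C1 | intermediate
16 | 2-[(1R,3S,4S)-3-bromo-4-chloro-4-methyl-1-(prop-1-en-2-yl)cyclohexyl]-5-(trimethylsilyl)pent-1-en-4-yn-3-one | C=C(C)[C@@]1(C(=C)C(=O)C#C[Si](C)(C)C)CC[C@](C)(Cl)[C@@H](Br)C1 | intermediate
17 | 5-bromo-2-[(1R,3S,4S)-3-bromo-4-chloro-4-methyl-1-(prop-1-en-2-yl)cyclohexyl]pent-1-en-4-yn-3-one | C=C(C)[C@@]1(C(=C)C(=O)C#CBr)CC[C@](C)(Cl)[C@@H](Br)C1 | intermediate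
18 | (6S,8S,9S)-4,8-dibromo-9-chloro-5,5,9-trimethyl-1-methylidenespiro[5.5]undec-3-en-2-one | C=C1C(=O)C=C(Br)C(C)(C)[C@]12CC[C@](C)(Cl)[C@@H](Br)C2 | intermediate
19 | (2R,6S,8S,9S)-4,8-dibromo-9-chloro-5,5,9-trimethyl-1-methylidenespiro[5.5]undec-3-en-2-ol | C=C1[C@H](O)C=C(Br)C(C)(C)[C@]12CC[C@](C)(Cl)[C@@H](Br)C2 | target

Total step count: 14. Longest linear sequence: 14 steps (1 to 19). The route therefore carries risk in two places, the key step 4 and the ring-A closure 13, for which no shorter sequence of established reactions was found.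

Steps most likely to fail

Step 13 (proposed new method). What may go wrong: hydrogen-atom transfer to the enone methylene instead of the isopropenyl group, 5-exo closure at C4, or reductive loss of the alkynyl bromine before the ring closes. The fallback uses established reactions only and sets out from 13. Iron-hydride Markovnikov hydroalkynylation of the isopropenyl group with (triisopropylsilyl)ethynyl phenyl sulfone (Fe(acac)3, PhSiH3, EtOH) would make the C5–C6 bond first and give the silylalkyne aldehyde F1. α-Methylenation as in step 9 would give the silylalkyne enal F2, and TBAF/AcOH the terminal alkyne enal F3. Anti addition of IBr (CH2Cl2, −78 °C) would place bromine on C5 and iodine on C4 cis to C6, giving the (E)-bromoiodoalkene enal F4. An intramolecular Nozaki–Hiyama–Kishi reaction (CrCl2, cat. NiCl2, DMF, high dilution), which should engage the C–I bond in preference to C–Br, would close ring A at C3–C4 to the C3-epimeric carbinol mixture F5. Dess–Martin oxidation would converge both epimers on 18, where the route is rejoined. The weak point of this fallback is possible β-elimination of the vicinal bromide from the alkenylchromium intermediate.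

Step 4 (key step). What may go wrong: insufficient discrimination of the two enantiotopic alkene faces by the catalyst, or partial closure at C11 to the γ-lactone. The fallback replaces catalytic desymmetrisation by classical resolution and sets out from 5. Uncatalysed bromolactonisation (NBS, NaHCO3, CH2Cl2/H2O, then acid) would give the racemic lactone acid F6 with the same relative configuration. Crystallisation with one enantiomer of 1-phenylethylamine would give the diastereomerically pure ammonium salt F7 (the amine's handedness is selected so that the salt of 6 is the less soluble one), and acidification returns 6.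

Step 7. What may go wrong: protonation, hydrochlorination or cationic oligomerisation of the isopropenyl group while the lactone is ionised by the Lewis acid. The fallback reorders the sequence so that no alkene is present during ionisation and sets out from 8. Opening with SOCl2/ZnCl2 would give the keto acid chloride F8, which is trapped with MeNHOMe·HCl/pyridine as the keto Weinreb amide F9. Wittig methylenation as in step 6 would give the isopropenyl Weinreb amide F10, and DIBAL-H (THF, −78 °C) would reduce it to 11.

Further compounds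
F1 | step 13 | 2-[(1R,3S,4S)-3-bromo-4-chloro-4-methyl-1-{2-methyl-4-[tri(propan-2-yl)silyl]but-3-yn-2-yl}cyclohexyl]acetaldehyde | CC(C)(C#C[Si](C(C)C)(C(C)C)C(C)C)[C@@]1(CC=O)CC[C@](C)(Cl)[C@@H](Br)C1
F2 | step 13 | 2-[(1R,3S,4S)-3-bromo-4-chloro-4-methyl-1-{2-methyl-4-[tri(propan-2-yl)silyl]but-3-yn-2-yl}cyclohexyl]prop-2-enal | CC(C)(C#C[Si](C(C)C)(C(C)C)C(C)C)[C@@]1(C(=C)C=O)CC[C@](C)(Cl)[C@@H](Br)C1
F3 | step 13 | 2-[(1R,3S,4S)-3-bromo-4-chloro-4-methyl-1-(2-methylbut-3-yn-2-yl)cyclohexyl]prop-2-enal | CC(C)(C#C)[C@@]1(C(=C)C=O)CC[C@](C)(Cl)[C@@H](Br)C1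
F4 | step 13 | 2-{(1S,3S,4S)-3-bromo-1-[(3E)-3-bromo-4-iodo-2-methylbut-3-en-2-yl]-4-chloro-4-methylcyclohexyl}prop-2-enal | CC(C)(/C(Br)=C\I)[C@@]1(C(=C)C=O)CC[C@](C)(Cl)[C@@H](Br)C1
F5 | step 13 | (6S,8S,9S)-4,8-dibromo-9-chloro-5,5,9-trimethyl-1-methylidenespiro[5.5]undec-3-en-2-ol, mixture of 2R and 2S | C=C1C(O)C=C(Br)C(C)(C)[C@]12CC[C@](C)(Cl)[C@@H](Br)C2
F6 | step 4 | racemic (1S*,4R*,6S*)-6-bromo-1-methyl-3-oxo-2-oxabicyclo[2.2.2]octane-4-carboxylic acid | OC(=O)[C@]12CC[C@](C)(OC1=O)[C@@H](Br)C2.OC(=O)[C@@]12CC[C@@](C)(OC1=O)[C@H](Br)C2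
F7 | step 4 | 1-phenylethylammonium (1S,4R,6S)-6-bromo-1-methyl-3-oxo-2-oxabicyclo[2.2.2]octane-4-carboxylate (amine stereochemistry not shown) | [O-]C(=O)[C@]12CC[C@](C)(OC1=O)[C@@H](Br)C2.CC([NH3+])c1ccccc1
F8 | step 7 | (1R,3S,4S)-1-acetyl-3-bromo-4-chloro-4-methylcyclohexane-1-carbonyl chloride | CC(=O)[C@@]1(C(=O)Cl)CC[C@](C)(Cl)[C@@H](Br)C1
F9 | step 7 | (1R,3S,4S)-1-acetyl-3-bromo-4-chloro-N-methoxy-N,4-dimethylcyclohexane-1-carboxamide | CC(=O)[C@@]1(C(=O)N(C)OC)CC[C@](C)(Cl)[C@@H](Br)C1
F10 | step 7 | (1R,3S,4S)-3-bromo-4-chloro-N-methoxy-N,4-dimethyl-1-(prop-1-en-2-yl)cyclohexane-1-carboxamide | C=C(C)[C@@]1(C(=O)N(C)OC)CC[C@](C)(Cl)[C@@H](Br)C1
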